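The ten-membered carbocycle is made by contracting a twelve-membered lactone. In the target (germacrane numbering) the ring ketone carbon C9 and the oxygen of the C12 acetoxymethyl group sit on the same side of the exocyclic C7=C11 unit (C9–C8–C7=C11–C12–O, later the spiro-epoxide); they are read as the two halves of an ester. The precursor is a macrolide in which O12 is acylated by the C9 enoate carbonyl and C8 is an allylic sulfone. Deprotonation drives C8 onto C9 through a six-membered transition state: one operation forms the C8–C9 bond, the E-enone and the free C12 alcohol and shrinks the ring from twelve to ten atoms. A double Sharpless epoxidation then sets all four stereocentres.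

Key step: step 9

Remark (numbering): germacrane locants are used for the skeleton: ring C1 (=CH), C2, C3, C4 (epoxide carbon bearing C15H2O), C5 (epoxide CH), C6, C7 (spiro carbon), C8, C9 (C=O), C10 (=C bearing C14H3); exocyclic C11 (epoxide carbon) bears C13H3 and C12H2O. The target is 4R,5R,7S,11R, 1(10)E, with C3/C6 cis on the 4,5-epoxide and C12 cis to C8.
Assumption (tartrate sense): D-(−)-diethyl tartrate is taken as the enantiomer that gives (2R)-epoxy alcohols, on the basis that L-(+)-diethyl tartrate gives the (2S,3S)-epoxide from an (E)-2-alken-1-ol; by the same face rule it should give 4R,5R and 7S,11R here.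
Assumption (supply): compounds 1, 2, 4, 8, 9 and 13 are bought.

Step 1
Reactants: 1 tert-butyldimethyl(prop-2-yn-1-yloxy)silane; 2 4-chlorobut-2-yn-1-ol
Product: 3 7-[(tert-butyldimethylsilyl)oxy]hepta-2,5-diyn-1-ol
Conditions: CuI, NaI, K2CO3, DMF, rt
Reagents that add atoms: none
Why: The copper acetylide of 1 displaces the propargylic chloride of 2 (activated in situ as the iodide) by SN2, a copper-mediated alkyne–propargyl halide coupling that gives the skipped diyne and leaves its two propargylic ends different (free OH versus silyl ether).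

Step 2
Reactants: 3 7-[(tert-butyldimethylsilyl)oxy]hepta-2,5-diyn-1-ol; 4 but-3-en-1-ylmagnesium bromide
Product: 6 (2E)-2-(but-3-en-1-yl)-7-[(tert-butyldimethylsilyl)oxy]hept-2-en-5-yn-1-ol, via alkenylmagnesium chelate 5 (not isolated)
Conditions: 4 (3.5 equiv), CuI (10 mol%), THF, 0 to 40 °C; aq. NH4Cl
Reagents that add atoms: but-3-en-1-ylmagnesium bromide (4), C=CCC[Mg]Br
Why: Copper-catalysed, alkoxide-directed anti-carbomagnesiation of the propargylic alcohol puts the butenyl group on the alkyne carbon next to CH2O (C4) and magnesium on C5 in a five-membered chelate, and protonation with retention leaves the C3 chain cis to C6 (E by CIP), which is the ring-cis C4=C5 geometry of the target; the silyl-ether alkyne has no directing alkoxide and should stay.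

Step 3
Reactants: 6 (2E)-2-(but-3-en-1-yl)-7-[(tert-butyldimethylsilyl)oxy]hept-2-en-5-yn-1-ol
Product: 7 (2E)-2-(but-3-en-1-yl)hept-2-en-5-yne-1,7-diol
Conditions: TBAF, THF, 0 °C; aq. NH4Cl
Reagents that add atoms: none
Why: Fluoride cleaves the primary silyl ether (standard desilylation) and frees the second propargylic alcohol, which is needed to direct the next carbometalation.

Step 4
Reactants: 7 (2E)-2-(but-3-en-1-yl)hept-2-en-5-yne-1,7-diol; 8 methylmagnesium bromide; 9 chloromethyl phenyl sulfide
Product: 11 (2E,5Z)-2-(but-3-en-1-yl)-6-methyl-5-[(phenylsulfanyl)methyl]hepta-2,5-diene-1,7-diol, via alkenylmagnesium chelate 10 (not isolated)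
Conditions: 8 (5 equiv), CuI (20 mol%), THF, 0 to 45 °C; then 9 (6 equiv), −20 °C to rt; aq. NH4Cl
Reagents that add atoms: methylmagnesium bromide (8), C[Mg]Br; chloromethyl phenyl sulfide (9), ClCSc1ccccc1
Why: A second alkoxide-directed anti-carbomagnesiation puts CH3 on C11 and magnesium on C7 cis to C12H2O, and copper-assisted alkylation of this alkenylmagnesium by the α-chloro sulfide with retention fixes C8 cis to C12 on the tetrasubstituted alkene (5Z), the geometry the acyl shift of step 9 needs.

Step 5
Reactants: 11 (2E,5Z)-2-(but-3-en-1-yl)-6-methyl-5-[(phenylsulfanyl)methyl]hepta-2,5-diene-1,7-diol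
Product: 12 (2E,5Z)-2-(but-3-en-1-yl)-6-methyl-5-[(phenylsulfonyl)methyl]hepta-2,5-diene-1,7-diol
Conditions: (NH4)6Mo7O24·4H2O (10 mol%), 30% H2O2, EtOH, 0 °C to rt
Reagents that add atoms: hydrogen peroxide, OO
Why: Molybdate-catalysed peroxide oxidation is chemoselective for sulfur (sulfide to sulfone through the sulfoxide) and should leave the alkenes and allylic alcohols untouched at this temperature.

Step 6
Reactants: 12 (2E,5Z)-2-(but-3-en-1-yl)-6-methyl-5-[(phenylsulfonyl)methyl]hepta-2,5-diene-1,7-diol; 13 methyl methacrylate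
Product: 14 methyl (2E,6E,9Z)-11-hydroxy-6-(hydroxymethyl)-2,10-dimethyl-9-[(phenylsulfonyl)methyl]undeca-2,6,9-trienoate
Conditions: 13 (10 equiv), Grubbs second-generation catalyst (5 mol%), CH2Cl2, 40 °C
Reagents that add atoms: methyl methacrylate (13), C=C(C)C(=O)OC
Why: Olefin cross-metathesis of the only monosubstituted alkene with excess methacrylate gives the trisubstituted enoate with the usual high E selectivity (the later 1(10)E geometry), while the tri- and tetrasubstituted alkenes are inert to the ruthenium carbene.

Step 7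
Reactants: 14 methyl (2E,6E,9Z)-11-hydroxy-6-(hydroxymethyl)-2,10-dimethyl-9-[(phenylsulfonyl)methyl]undeca-2,6,9-trienoate
Product: 15 (2E,6E,9Z)-11-hydroxy-6-(hydroxymethyl)-2,10-dimethyl-9-[(phenylsulfonyl)methyl]undeca-2,6,9-trienoic acid
Conditions: LiOH, THF/MeOH/H2O, rt; then 1 M HCl to pH 4
Reagents that add atoms: lithium hydroxide, [Li+].[OH-]
Why: Saponification of the methyl enoate (BAc2); aqueous hydroxide at room temperature should not deprotonate the sulfone or move the alkenes.

Step 8
Reactants: 15 (2E,6E,9Z)-11-hydroxy-6-(hydroxymethyl)-2,10-dimethyl-9-[(phenylsulfonyl)methyl]undeca-2,6,9-trienoic acid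
Product: 17 (3E,7E,10Z)-7-(hydroxymethyl)-3,11-dimethyl-10-[(phenylsulfonyl)methyl]-1-oxacyclododeca-3,7,10-trien-2-one, via mixed anhydride 16 (not isolated)
Conditions: 2-methyl-6-nitrobenzoic anhydride (1.3 equiv), DMAP (3 equiv), CH2Cl2, rt, slow addition of 15 to about 1 mM
Reagents that add atoms: none
Why: Shiina macrolactonisation: the mixed anhydride is acylated intramolecularly by the C12 hydroxyl to give the twelve-membered lactone, because lactonisation onto the C15 hydroxyl would need an eight-membered ring holding the E-enoate and intermolecular acylation is held back by slow addition at high dilution.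

Step 9
Reactants: 17 (3E,7E,10Z)-7-(hydroxymethyl)-3,11-dimethyl-10-[(phenylsulfonyl)methyl]-1-oxacyclododeca-3,7,10-trien-2-one
Product: 19 (2E,6E,9Z)-6-(hydroxymethyl)-9-(1-hydroxypropan-2-ylidene)-2-methyl-10-(phenylsulfonyl)cyclodeca-2,6-dien-1-one, via dilithiated sulfone 18 (not isolated)
Conditions: LiHMDS (2.3 equiv), THF, −78 to −20 °C; aq. NH4Cl
Reagents that add atoms: none
Why: LiHMDS removes the C15–OH proton and the C8–H next to the sulfone; the lithiated allylic sulfone adds to the lactone carbonyl C9, which the cis C8–C7=C11–C12–O array holds within reach, the tetrahedral alkoxide expels O12, and the β-keto sulfone so formed is deprotonated at once by the released alkoxide, which makes the O→C acyl shift irreversible. The closest known reaction type is the Claisen/Dieckmann acylation of an α-sulfonyl carbanion by an ester, here run as an intramolecular acyl migration of the Baker–Venkataraman kind. The only ring closed is the ten-membered carbocycle, formed by transannular 6-exo-trig attack (C8, C7, C11, C12, O12 and C9 in the transition state), so that the twelve-membered lactone loses O12, C12 and C11 to a side chain and gains C8. No lasting stereocentre is made (the C8 epimers converge in step 10) and the three alkene geometries are carried through unchanged. The selectivity needed is C-acylation ahead of 1,4-elimination of the carboxylate from the allyl anion and ahead of E/Z scrambling at C7=C11; the Z placement of C8 and C12, lithium chelation between sulfonyl and carbonyl oxygens and −78 °C should secure the six-membered path, and attack by O15 is excluded because it would need an eight-membered ring holding the E-enoate.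

Step 10
Reactants: 19 (2E,6E,9Z)-6-(hydroxymethyl)-9-(1-hydroxypropan-2-ylidene)-2-methyl-10-(phenylsulfonyl)cyclodeca-2,6-dien-1-one
Product: 20 (2E,6E,9Z)-6-(hydroxymethyl)-9-(1-hydroxypropan-2-ylidene)-2-methylcyclodeca-2,6-dien-1-one
Conditions: SmI2 (2.5 equiv), THF/MeOH, −78 °C
Reagents that add atoms: none
Why: Single-electron reduction of the α-sulfonyl ketone cleaves the C8–S bond and the samarium dienolate is protonated at C8 (kinetic α-protonation), so the C7=C11 alkene stays out of conjugation with its geometry intact, while the enone is reduced far more slowly at −78 °C.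

Step 11
Reactants: 20 (2E,6E,9Z)-6-(hydroxymethyl)-9-(1-hydroxypropan-2-ylidene)-2-methylcyclodeca-2,6-dien-1-one
Product: 22 (4R,5R,7S,11R)-4,5:7,11-diepoxy-12,15-dihydroxygermacr-1(10)E-en-9-one, via 4,5-monoepoxide 21 (not isolated)
Conditions: Ti(OiPr)4 (0.4 equiv), D-(−)-diethyl tartrate (0.5 equiv), t-BuOOH (4 equiv, in decane), 4 Å MS, CH2Cl2, −20 °C
Reagents that add atoms: tert-butyl hydroperoxide, CC(C)(C)OO
Why: Katsuki–Sharpless asymmetric epoxidation at both primary allylic alcohols: titanium-bound C15–OH and C12–OH deliver oxygen to the C4=C5 and C7=C11 faces dictated by the D-(−)-tartrate ligand and so should set 4R,5R and 7S,11R by reagent control (whichever monoepoxide forms first converges on 22), while the enone alkene is no allylic alcohol and is left.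

Step 12
Reactants: 22 (4R,5R,7S,11R)-4,5:7,11-diepoxy-12,15-dihydroxygermacr-1(10)E-en-9-one
Product: 23 (4R,5R,7S,11R)-12,15-diacetoxy-4,5:7,11-diepoxygermacr-1(10)E-en-9-one (CNP0185847.3)
Conditions: Ac2O, pyridine, DMAP (cat.), CH2Cl2, 0 °C
Reagents that add atoms: acetic anhydride, CC(=O)OC(C)=O
Why: DMAP-catalysed acetylation of the two primary alcohols under mild, buffered conditions that should spare the epoxides and the β-epoxy ketone.

Compound list
1 | tert-butyldimethyl(prop-2-yn-1-yloxy)silane | C#CCO[Si](C)(C)C(C)(C)C | starting material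
2 | 4-chlorobut-2-yn-1-ol | OCC#CCCl | starting material
3 | 7-[(tert-butyldimethylsilyl)oxy]hepta-2,5-diyn-1-ol | OCC#CCC#CCO[Si](C)(C)C(C)(C)C | intermediate
4 | but-3-en-1-ylmagnesium bromide | C=CCC[Mg]Br | starting material
5 | alkenylmagnesium chelate of step 2 (2,5-dihydro-1,2-oxamagnesole: Mg on C5 and on O15; not isolated) | C=CCCC1=C(CC#CCO[Si](C)(C)C(C)(C)C)[Mg]OC1 | intermediate
6 | (2E)-2-(but-3-en-1-yl)-7-[(tert-butyldimethylsilyl)oxy]hept-2-en-5-yn-1-ol | OC/C(CCC=C)=C/CC#CCO[Si](C)(C)C(C)(C)C | intermediate
7 | (2E)-2-(but-3-en-1-yl)hept-2-en-5-yne-1,7-diol | OC/C(CCC=C)=C/CC#CCO | intermediate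
8 | methylmagnesium bromide | C[Mg]Br | starting material
9 | chloromethyl phenyl sulfide | ClCSc1ccccc1 | starting material
10 | alkenylmagnesium chelate of step 4 (Mg on C7 and O12, bromomagnesium alkoxide at O15; not isolated) | C=CCC/C(CO[Mg]Br)=C\CC1=C(C)CO[Mg]1 | intermediate
11 | (2E,5Z)-2-(but-3-en-1-yl)-6-methyl-5-[(phenylsulfanyl)methyl]hepta-2,5-diene-1,7-diol | OC/C(CCC=C)=C/C/C(CSc1ccccc1)=C(\C)CO | intermediate
12 | (2E,5Z)-2-(but-3-en-1-yl)-6-methyl-5-[(phenylsulfonyl)methyl]hepta-2,5-diene-1,7-diol | OC/C(CCC=C)=C/C/C(CS(=O)(=O)c1ccccc1)=C(\C)CO | intermediate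
13 | methyl methacrylate | C=C(C)C(=O)OC | starting material
14 | methyl (2E,6E,9Z)-11-hydroxy-6-(hydroxymethyl)-2,10-dimethyl-9-[(phenylsulfonyl)methyl]undeca-2,6,9-trienoate | COC(=O)/C(C)=C/CC/C(CO)=C\C/C(CS(=O)(=O)c1ccccc1)=C(\C)CO | intermediate
15 | (2E,6E,9Z)-11-hydroxy-6-(hydroxymethyl)-2,10-dimethyl-9-[(phenylsulfonyl)methyl]undeca-2,6,9-trienoic acid | OC(=O)/C(C)=C/CC/C(CO)=C\C/C(CS(=O)(=O)c1ccccc1)=C(\C)CO | intermediate
16 | mixed anhydride of 15 with 2-methyl-6-nitrobenzoic acid (not isolated) | Cc1cccc([N+](=O)[O-])c1C(=O)OC(=O)/C(C)=C/CC/C(CO)=C\C/C(CS(=O)(=O)c2ccccc2)=C(\C)CO | intermediate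
17 | (3E,7E,10Z)-7-(hydroxymethyl)-3,11-dimethyl-10-[(phenylsulfonyl)methyl]-1-oxacyclododeca-3,7,10-trien-2-one (12-membered lactone, O12 on the C9 carbonyl) | O=C1OC/C(C)=C(\CS(=O)(=O)c2ccccc2)C/C=C(CO)\CC/C=C1\C | intermediate
18 | dilithiated 17 (carbanion at C8, alkoxide at O15; not isolated) | [Li+].[Li+].O=C1OC/C(C)=C(\[CH-]S(=O)(=O)c2ccccc2)C/C=C(C[O-])\CC/C=C1\C | intermediate
19 | (2E,6E,9Z)-6-(hydroxymethyl)-9-(1-hydroxypropan-2-ylidene)-2-methyl-10-(phenylsulfonyl)cyclodeca-2,6-dien-1-one (both epimers at the sulfonyl carbon C8) | O=C1C(S(=O)(=O)c2ccccc2)/C(=C(/C)CO)C/C=C(CO)\CC/C=C1\C | intermediate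
20 | (2E,6E,9Z)-6-(hydroxymethyl)-9-(1-hydroxypropan-2-ylidene)-2-methylcyclodeca-2,6-dien-1-one (open form; may equilibrate with the O12–C9 hemiketal) | O=C1C/C(=C(/C)CO)C/C=C(CO)\CC/C=C1\C | intermediate
21 | (4R,5R)-4,5-epoxy-12,15-dihydroxygermacra-1(10)E,7(11)Z-dien-9-one (monoepoxide, not isolated) | OC[C@]12CC/C=C(\C)C(=O)C/C(=C(/C)CO)C[C@H]1O2 | intermediate
22 | (4R,5R,7S,11R)-4,5:7,11-diepoxy-12,15-dihydroxygermacr-1(10)E-en-9-one | OC[C@]12CC/C=C(\C)C(=O)C[C@]3(C[C@H]1O2)O[C@]3(C)CO | intermediate
23 | (4R,5R,7S,11R)-12,15-diacetoxy-4,5:7,11-diepoxygermacr-1(10)E-en-9-one (CNP0185847.3) | CC(=O)OC[C@]12CC/C=C(\C)C(=O)C[C@]3(C[C@H]1O2)O[C@]3(C)COC(C)=O | target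

Total step count: 12
Longest linear sequence: 12 steps (1/2 to 23)

Steps most likely to fail

Step 9 (key step). What may go wrong: the lithiated allylic sulfone may expel the carboxylate by 1,4-elimination, which would open the lactone, faster than it is C-acylated, or it may lose the C7=C11 geometry before the acyl shift. Fallback: the leaving group is taken out of play by keeping the ester open and both oxygens silylated, at the price of closing the ten-membered ring directly and without the six-membered transition state. Setting out from 14, TBSCl and imidazole should give the bis(silyl ether) ester F1. LiHMDS at high dilution should then close C8–C9 by a Dieckmann-type sulfone–ester condensation to the cyclic β-keto sulfone bis(silyl ether) F2, in which a silyloxy group cannot leave. SmI2 should remove the sulfone to give the bis(silyl ether) trienone F3, and HF·pyridine should return the route at 20.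

Step 4. What may go wrong: sluggish carbomagnesiation of the internal alkyne, or slow C-alkylation of the hindered alkenylmagnesium, so that O-alkylation of the alkoxides or simple protonation competes. Fallback: setting out from 7, the same carbomagnesiation is quenched with iodine instead, which should give the vinyl iodide F4 with iodine cis to C12H2OH. A Migita–Kosugi–Stille coupling with tributyl[(phenylsulfanyl)methyl]stannane (Pd(PPh3)4, CuI, DMF) should then install the CH2SPh group with retention and return the route at 11.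

Step 11. What may go wrong: the face demanded by the tartrate may conflict with the face the ring conformation exposes, giving incomplete reagent control at one alkene, or the titanium Lewis acid may open the tetrasubstituted epoxy alcohol. Fallback: setting out from 20, both alcohols are acetylated first (Ac2O, pyridine) to the diacetate F5. A ketone-catalysed dioxirane (Shi) epoxidation, with the fructose-derived ketone enantiomer chosen by the spiro transition-state model, should then epoxidise the two electron-rich alkenes without a Lewis acid and leave the enone, returning the route at 23.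

Further compounds
F1 | step 9 | methyl (2E,6E,9Z)-11-[(tert-butyldimethylsilyl)oxy]-6-{[(tert-butyldimethylsilyl)oxy]methyl}-2,10-dimethyl-9-[(phenylsulfonyl)methyl]undeca-2,6,9-trienoate | COC(=O)/C(C)=C/CC/C(CO[Si](C)(C)C(C)(C)C)=C\C/C(CS(=O)(=O)c1ccccc1)=C(\C)CO[Si](C)(C)C(C)(C)C
F2 | step 9 | bis(tert-butyldimethylsilyl) ether of 19 | O=C1C(S(=O)(=O)c2ccccc2)/C(=C(/C)CO[Si](C)(C)C(C)(C)C)C/C=C(CO[Si](C)(C)C(C)(C)C)\CC/C=C1\C
F3 | step 9 | bis(tert-butyldimethylsilyl) ether of 20 | O=C1C/C(=C(/C)CO[Si](C)(C)C(C)(C)C)C/C=C(CO[Si](C)(C)C(C)(C)C)\CC/C=C1\C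
F4 | step 4 | (2E,5Z)-2-(but-3-en-1-yl)-5-iodo-6-methylhepta-2,5-diene-1,7-diol | OC/C(CCC=C)=C/C/C(I)=C(\C)CO
F5 | step 11 | diacetate of 20 | O=C1C/C(=C(/C)COC(C)=O)C/C=C(COC(C)=O)\CC/C=C1\C
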